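The runs stem from a simulated flask for substances that don't exist, noise included.

The ratio c(target) / (c(target) + c(isomer of the product)), the selectivity of the pair, was the meeting's item for this flask.

in all of them: solid substrate 0.40 M
- red: protic impurity 0.020 M; the very flask that is asked about, followed so far
- teal: protic impurity 0.013 M; run made earlier
- flask: protic impurity 0.0200 M; time 2.5 h

red run (percent of the solid substrate charged)

| time / min | target / % | isomer of the product / % | solid substrate / % |
|---|---|---|---|
| 6.00 | 6.3 | 0.3 | 16.4 |
| 12.0 | 14.4 | 0.6 | 4.7 |
| 20.0 | 20.8 | 1.9 | 0.7 |
| 25.0 | 22.4 | 2.5 | 0.2 |
| 30.0 | 24.7 | 3.7 | 0.8 |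

teal run (percent of the solid substrate charged)

| time / h | target / % | isomer of the product / % | solid substrate / % |
|---|---|---|---|
| 0.200 | 14.8 | 0.7 | 6.4 |
| 0.667 | 26.1 | 5.9 | 0.3 |
| 1.33 | 28.4 | 10.3 | 0 |
| 2.00 | 27.4 | 13.9 | 0 |
| 2.50 | 26.3 | 13.8 | 1.2 |

(scatter of a reading: 0.5 percentage points)

1. share of target in target plus isomer of the product at 2.0 min
2. share of target in target plus isomer of the product at 2.5 h
3. which of target and isomer of the product there is more of at 2.5 h

- solid substrate is a solid; its amount is given per volume of the solution
- steps thought possible: starting material <-> target; target <-> isomer of the product; isomer of the product <-> starting material; starting material + protic impurity -> quenched substrate; solid substrate <-> starting material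
- at the start none of the solid substrate is in solution

The first speaker noted that the red run, which is this flask so far, and the teal run differ in protic impurity, 0.020 M against 0.013 M. Yet red showed a share of 96.0 % at 12.0 min and teal 95.5 % at 0.200 h, the same time, and the two agree within the scatter. The second speaker therefore proposed carrying teal's end over to the flask. Pooling teal's readings at 2.00 h and 2.50 h gives 66.0 %, and this late share, the pair's share at the end of a run, was minuted as the figure to use at 2.5 h, with target ahead. The third speaker added that red's share falls from 95.5 % at 6.00 min to 87.0 % at 30.0 min, so at 2.0 min it should stand above the first of these.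

The forecast gave 98 % at 2.0 min and 65.5 % at 2.5 h, with target leading, since “Equilibrium ratios don't depend on the quench”. Its late figure lies 0.50 percentage points below the late share.

The flask gives 97.9 % at 2.0 min and 65.2 % at 2.5 h, with target at 26.6 % and isomer of the product at 14.2 %.

    starting material ⇌ target (K = 0.500, k = 4.00 × 10⁻⁴ s⁻¹)
    target ⇌ isomer of the product (K = 0.600, k = 1.40 × 10⁻⁴ s⁻¹)
    isomer of the product ⇌ starting material (k = 2.00 × 10⁻⁵ s⁻¹)
    starting material + protic impurity → quenched substrate (k = 0.00630 M⁻¹ s⁻¹)
    solid substrate ⇌ starting material, rate k5*(cs5 - [starting material]) while solid is left; crystals form when [starting material] > cs5 (solubility = 0.310 M, k = 0.0130 s⁻¹)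

A late share of 66.0 % puts target ahead of isomer of the product, and the flask has target ahead. The main reason for a value so far below the early one is the step between target and isomer of the product, run both ways: the run with that step struck out ends at 90.7 % instead of 65.2 %. In this flask the step to quenched substrate makes no difference to this share; carried to the neighbour charged with 0.034 M of protic impurity, the late share of 66.0 % again puts target ahead, and that neighbour ends with target at 25.7 % and isomer of the product at 13.7 %, a share of 65.2 %.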